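The earlier runs and the new flask are simulated on assumed constants; scatter was added.

Take as the fixed thing in Wednesday's flask a rate, not an amount: if the isomer of the product grows one-way out of a target that stands steady, the isomer counted in standing loads of target gains the same number of turnovers each day. You ask for a quick number, so here is my count.

- Wednesday's: solid substrate 0.80 M; protic impurity 0.40 M; the very flask that is asked about, followed so far
- flask: solid substrate 0.80 M; protic impurity 0.400 M; time 15 d

Wednesday's run (percent of the solid substrate charged)

| time / d | isomer of the product / % | target / % |
|---|---|---|
| 0.500 | 0 | 1.7 |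
| 1.67 | 2.7 | 4.4 |
| 2.50 | 4.0 | 5.4 |
| 4.00 | 8.0 | 4.1 |
| 6.00 | 8.8 | 4.3 |
| 8.00 | 11.4 | 3.7 |

(each reading ± 1 percentage point)

- given per volume of solution although it is solid: solid substrate
- the numbers in the tables scatter with a standard deviation of 1 percentage point
- at the start none of the solid substrate is in solution

- share of isomer of the product in isomer of the product plus target at 12 h
- share of isomer of the product in isomer of the product plus target at 15 d
- which of isomer of the product and target there is more of at 15 d

I call k, the isomer formed per day per fraction of the charge standing as target, the turnover rate, a pseudo-first-order constant, and I read it from the last reading: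

k = 11.4 % / (3.7 % × 8.00 d) = 0.385 d⁻¹

The turnovers are N = k × time, and the share of isomer is N/(1 + N):

at 12 h: N = 0.193, share 16.1 %

at 15 d: N = 5.78, share 85.2 %

The count assumes a steady target, and the target readings only roughly allow that: they rise from 1.7 % at 0.500 d and then lie between 3.7 % and 5.4 % from 1.67 d on. A scatter of 1 percentage point on a target reading of 3.7 % keeps this loose too. One turnover falls at 2.60 d, earlier than 15 d, so I put the isomer ahead at the end.

The forecast gives 12 % and 85 % with isomer of the product ahead, reading “a sequence: dissolving substrate → target → isomer”, and its early share is lower than mine.

The flask gives 11.9 % at 12 h and 81.7 % at 15 d, with isomer of the product ahead, 16.1 % against 3.62 % of the charge. The relaxation half-life of target and isomer, 1.30 d, is short against the 15 d. My count stands 4.2 points high early and 3.5 points high late, and where the flask has equal isomer and target, at 3.29 d, k gives N = 1.27.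

    solid substrate ⇌ starting material, rate k1*(cs1 - [starting material]) while solid is left; crystals form when [starting material] > cs1 (solubility = 0.640 M, k = 9.40 × 10⁻⁶ s⁻¹)
    starting material + protic impurity → quenched substrate (k = 9.30 × 10⁻⁵ L mol⁻¹ s⁻¹)
    starting material ⇌ target (K = 0.120, k = 9.20 × 10⁻⁵ s⁻¹)
    target ⇌ isomer of the product (K = 6.00, k = 5.30 × 10⁻⁶ s⁻¹)

In the neighbouring flask with 1.6 M of protic impurity, the same k, with the target again taken as steady, gives 16.1 % at 12 h and 85.2 % at 15 d. That flask computes 14.8 % and 99.7 %, with isomer at 0.205 % of the charge, target at 0 % and quenched substrate at 99.8 % at 15.0 d.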